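**Plan**
- Retrosynthesis cuts, in this order: (a) the ring C4–OH back to C4–H (C–H borylation/oxidation); (b) the side-chain bond C5–C6, counted from the ring, back to two N-acyloxyphthalimides, a 6-arylhexanoate and nonanoate (Ni-electrocatalytic doubly decarboxylative sp3–sp3 coupling); (c) the aryl-C1=C2 bond of the C6 acid back to o-vanillin and a C5 phosphonium acid (Wittig).
- Forward: the benzene ring is bought with its CHO/OH/OMe 1,2,3-pattern; chain carbons C1–C5 plus a carboxyl are attached by Wittig/hydrogenation; the only phenol is acetylated; C6–C13 are added in the key step; the free 4-OH comes last.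
- Enabling features: C5 and C6 of the chain are plain CH2 groups in an unbranched polymethylene chain, so each half is a primary alkyl radical available from a cheap acid one carbon longer (6-arylhexanoic acid, nonanoic acid). C5 is insulated from the benzene ring by four CH2 groups. In the ring, the contiguous C1(OAc)/C2(OMe)/C6(alkyl) substituents leave C4–H as the only C–H without an ortho neighbour.
- Helpers: the phthalimide-N-oxy activating groups on both carboxyls leave with CO2 in the key step itself; no protecting group is used, the acetate being that of the target.
- Stereochemistry: none to set; the E/Z mixture from the Wittig step is erased by hydrogenation.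

Key step: step 6

Assumption: the target has no stereocentre and no stereogenic double bond, so the SMILES defines one achiral compound and no enantiocontrol is required.

**Route**

Step 1
Reactants: 1 o-vanillin (2-hydroxy-3-methoxybenzaldehyde); 2 (4-carboxybutyl)triphenylphosphonium bromide
Product: 4 6-(2-hydroxy-3-methoxyphenyl)hex-5-enoic acid (E/Z mixture), via phosphonium ylide 3 (not isolated)
Conditions: 2 (1.5 equiv), KOtBu (4 equiv), THF, 0 °C → rt; then 1 M HCl
Reagents that add atoms: none
Why: Wittig olefination, in which the non-stabilised carboxylate ylide 3 should add to the aldehyde of 1 even in its phenoxide form, as such ylides do with salicylaldehydes; the alkene geometry is irrelevant because the double bond is hydrogenated next, and no stereocentre is formed.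

Step 2
Reactants: 4 6-(2-hydroxy-3-methoxyphenyl)hex-5-enoic acid
Product: 5 6-(2-hydroxy-3-methoxyphenyl)hexanoic acid
Conditions: H2 (1 atm), 10% Pd/C, EtOAc, rt
Reagents that add atoms: none
Why: Heterogeneous catalytic hydrogenation of a 1,2-disubstituted styrene over Pd/C is fast at 1 atm and should leave the arene, the methyl ether, the phenol and the acid untouched.

Step 3
Reactants: 5 6-(2-hydroxy-3-methoxyphenyl)hexanoic acid
Product: 6 6-(2-acetoxy-3-methoxyphenyl)hexanoic acid
Conditions: Ac2O (1.5 equiv), 2 M aq. NaOH (2.2 equiv), 0 °C; then HCl to pH 2
Reagents that add atoms: acetic anhydride, CC(=O)OC(C)=O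
Why: Schotten–Baumann-type O-acetylation, in which the phenoxide is acetylated in cold aqueous alkali faster than the anhydride hydrolyses while the carboxylate returns as the free acid on acidification, so the acetate of the target is installed while only one phenol exists.

Step 4
Reactants: 6 6-(2-acetoxy-3-methoxyphenyl)hexanoic acid
Product: 7 1,3-dioxoisoindolin-2-yl 6-(2-acetoxy-3-methoxyphenyl)hexanoate
Conditions: N-hydroxyphthalimide (1.1 equiv), DIC (1.1 equiv), DMAP (5 mol%), CH2Cl2, rt
Reagents that add atoms: N-hydroxyphthalimide, O=C1c2ccccc2C(=O)N1O
Why: Carbodiimide (Steglich-type) esterification with N-hydroxyphthalimide should give the bench-stable redox-active ester, the hindered aryl acetate being inert to DIC/DMAP at rt.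

Step 5
Reactants: 8 nonanoic acid
Product: 9 1,3-dioxoisoindolin-2-yl nonanoate
Conditions: N-hydroxyphthalimide (1.1 equiv), DIC (1.1 equiv), DMAP (5 mol%), CH2Cl2, rt
Reagents that add atoms: N-hydroxyphthalimide, O=C1c2ccccc2C(=O)N1O
Why: The same carbodiimide esterification turns the cheap C9 acid into its redox-active ester, the radical precursor for the octyl half.

Step 6
Reactants: 7 1,3-dioxoisoindolin-2-yl 6-(2-acetoxy-3-methoxyphenyl)hexanoate (1 equiv); 9 1,3-dioxoisoindolin-2-yl nonanoate (3 equiv)
Product: 10 2-methoxy-6-tridecylphenyl acetate
Conditions: NiCl2·6H2O (20 mol%), 2,2':6',2''-terpyridine (20 mol%), AgNO3 (0.3 equiv), NMP, (+)Mg/(−)RVC, undivided cell, constant current, rt; aq. HCl work-up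
Reagents that add atoms: none
Why: Low-valent Ni(terpy), generated at the carbon cathode (coated in situ with Ag nanoparticles from AgNO3), transfers an electron to each N-acyloxyphthalimide, whose radical anion fragments to phthalimide anion, CO2 and a primary alkyl radical; capture of both radicals at nickel and reductive elimination forms the C(sp3)–C(sp3) bond, the electrons coming from the sacrificial Mg anode. The closest known reaction type is the Ni-electrocatalytic doubly decarboxylative C(sp3)–C(sp3) coupling of redox-active esters, a reductive counterpart of the Kolbe electrolysis that is established for primary–primary heterocoupling. No ring is closed and no stereocentre is created. The step needs cross- over homo-coupling; both radicals are unstabilised primary ones of like reactivity, so the outcome is statistical and is steered by the threefold excess of the cheap ester 9, the by-product hydrocarbon eluting well ahead of ester 10. It also needs the ring to survive: the manifold is cathodic, so the electron-rich guaiacyl ring (oxidisable at a Kolbe anode) and the aryl acetate (labile in the alkaline methanol of a Kolbe electrolysis) should be untouched. The radical centre of the aryl half is separated from the ring by four CH2 groups and has no β-heteroatom, so neither benzylic stabilisation, cyclisation onto the arene nor elimination should compete.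

Step 7
Reactants: 10 2-methoxy-6-tridecylphenyl acetate
Product: 12 Ardisiphenol D (4-hydroxy-2-methoxy-6-tridecylphenyl acetate), via aryl pinacol boronate 11 (not isolated)
Conditions: [Ir(OMe)(cod)]2 (1.5 mol%), dtbpy (3 mol%), B2pin2 (1.0 equiv), THF, 80 °C; evaporate volatiles; then Oxone (1 equiv), acetone/H2O, rt, 10 min; NaHSO3 quench
Reagents that add atoms: bis(pinacolato)diboron, CC1(C)OB(OC1(C)C)B1OC(C)(C)C(C)(C)O1 (boron of 11); Oxone (potassium peroxymonosulfate), [K+].[O-]S(=O)(=O)OO (phenolic oxygen of 12)
Why: One-pot Ir-catalysed aromatic C–H borylation/oxidation, in which the sterically governed borylation should enter at C4–H (para to the acetoxy group), the only ring C–H of 10 without an ortho substituent, and Oxone then converts C–B into C–OH at that position under weakly acidic conditions that the hindered aryl acetate tolerates.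

**Compound list**
1 | o-vanillin (2-hydroxy-3-methoxybenzaldehyde) | COc1cccc(C=O)c1O | starting material
2 | (4-carboxybutyl)triphenylphosphonium bromide | OC(=O)CCCC[P+](c1ccccc1)(c1ccccc1)c1ccccc1.[Br-] | starting material
3 | potassium 5-(triphenyl-λ5-phosphanylidene)pentanoate (ylide, not isolated) | [K+].[O-]C(=O)CCCC=P(c1ccccc1)(c1ccccc1)c1ccccc1 | intermediate
4 | 6-(2-hydroxy-3-methoxyphenyl)hex-5-enoic acid (E/Z mixture, geometry not controlled) | COc1cccc(C=CCCCC(=O)O)c1O | intermediate
5 | 6-(2-hydroxy-3-methoxyphenyl)hexanoic acid | COc1cccc(CCCCCC(=O)O)c1O | intermediate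
6 | 6-(2-acetoxy-3-methoxyphenyl)hexanoic acid | CC(=O)Oc1c(OC)cccc1CCCCCC(=O)O | intermediate
7 | 1,3-dioxoisoindolin-2-yl 6-(2-acetoxy-3-methoxyphenyl)hexanoate | CC(=O)Oc1c(OC)cccc1CCCCCC(=O)ON1C(=O)c2ccccc2C1=O | intermediate
8 | nonanoic acid | CCCCCCCCC(=O)O | starting material
9 | 1,3-dioxoisoindolin-2-yl nonanoate | CCCCCCCCC(=O)ON1C(=O)c2ccccc2C1=O | intermediate
10 | 2-methoxy-6-tridecylphenyl acetate | CCCCCCCCCCCCCc1cccc(OC)c1OC(C)=O | intermediate
11 | 2-methoxy-4-(4,4,5,5-tetramethyl-1,3,2-dioxaborolan-2-yl)-6-tridecylphenyl acetate (not isolated) | CCCCCCCCCCCCCc1cc(B2OC(C)(C)C(C)(C)O2)cc(OC)c1OC(C)=O | intermediate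
12 | Ardisiphenol D (4-hydroxy-2-methoxy-6-tridecylphenyl acetate; achiral) | CCCCCCCCCCCCCc1cc(O)cc(OC)c1OC(C)=O | target

**Step count**
Total steps: 7. Longest linear sequence: 6 (steps 1, 2, 3, 4, 6, 7 from o-vanillin); step 5 is a one-step side branch.

**Steps most likely to fail, with fallbacks**

Step 6. The aryl ester 7 may be lost to homo-coupling, or to premature reduction of its radical (hydrogen abstraction from solvent, β-hydride elimination at nickel), and the Mg anode may passivate. The fallback replaces the coupling of two electrophiles by a coupling of one electrophile with one nucleophile, so cross-selectivity is inherent. It sets out from compound 7 and comes back at compound 10. Octylmagnesium bromide (2 equiv) and ZnCl2 (1 equiv, slight excess) in THF should give di-n-octylzinc F1. F1 is coupled with 7 in a Ni-catalysed decarboxylative alkyl–alkyl Negishi reaction (NiCl2·glyme, 4,4'-di-tert-butyl-2,2'-bipyridine, THF/DMF, rt); dialkylzincs do not attack aryl acetates at rt. This should give 10 directly.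

Step 7. Positional control of the C–H borylation may be incomplete (entry next to the methoxy group or at the benzylic CH2), turnover on the electron-rich ring may be slow, and the hydroquinone monoacetate may be over-oxidised by excess Oxone. The fallback reaches the same boronate by polar, phenol-directed chemistry. It sets out from compound 10 and comes back at compound 11. Methanolysis (K2CO3 cat., MeOH, rt) should give 2-methoxy-6-tridecylphenol F2. NBS (MeCN, 0 °C) should brominate para to the free OH, both ortho positions being blocked, to give 4-bromo-2-methoxy-6-tridecylphenol F3. Ac2O/pyridine should give 4-bromo-2-methoxy-6-tridecylphenyl acetate F4. Miyaura borylation (B2pin2, KOAc, Pd(dppf)Cl2, dioxane, 80 °C) should then deliver 11, which is oxidised as in step 7, or with an amine N-oxide if the peroxysulfate proves too harsh.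

Step 1. Phenoxide formation may deactivate the aldehyde of 1, so that the ylide is consumed by proton transfer and decomposition and conversion stalls. The fallback masks the phenol with a group that the hydrogenation removes anyway. It sets out from compound 1 and comes back at compound 5. BnBr/K2CO3 (DMF, rt) should give 2-(benzyloxy)-3-methoxybenzaldehyde F5. Wittig reaction with ylide 3 (from 2 and KOtBu, THF) should give 6-[2-(benzyloxy)-3-methoxyphenyl]hex-5-enoic acid F6. H2 over Pd/C (EtOAc/MeOH) should saturate the alkene and cleave the benzyl ether in one operation to give 5.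

**Further compounds**
F1 | step 6 | di-n-octylzinc | CCCCCCCC[Zn]CCCCCCCC
F2 | step 7 | 2-methoxy-6-tridecylphenol | CCCCCCCCCCCCCc1cccc(OC)c1O
F3 | step 7 | 4-bromo-2-methoxy-6-tridecylphenol | CCCCCCCCCCCCCc1cc(Br)cc(OC)c1O
F4 | step 7 | 4-bromo-2-methoxy-6-tridecylphenyl acetate | CCCCCCCCCCCCCc1cc(Br)cc(OC)c1OC(C)=O
F5 | step 1 | 2-(benzyloxy)-3-methoxybenzaldehyde | COc1cccc(C=O)c1OCc1ccccc1
F6 | step 1 | 6-[2-(benzyloxy)-3-methoxyphenyl]hex-5-enoic acid (E/Z mixture) | COc1cccc(C=CCCCC(=O)O)c1OCc1ccccc1
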